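## Retrosynthetic overview
1. Structural feature: ring A (C4a, C5, C6, C7, C8, C8a) is a phloroglucinol with oxygen on C5, C7 and C8a, and it carries the C4 acyl carbon on C4a. This is the folded form of a linear 3,5,7-triketo ester, so ring A is closed from a chain instead of being bought.
2. Late stage: cleave the 4'-O-MOM ether, undo the C2=C3 unsaturation (flavone ⇒ 3-prenylflavanone), then open O1–C2 of ring C (retro-oxa-Michael) ⇒ 2',4',6'-trihydroxy-α-prenylchalcone.
3. Key disconnection C4a–C8a: ring A ⇒ methyl triketo ester ⇒ its lactone, a 6-(2-oxoalkyl)-4-hydroxy-2-pyranone that already holds C2, C3, C4, the prenyl group and ring B.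
4. Pyranone ⇒ C4–C4a acylation of the dianion of 4-hydroxy-6-methyl-2-pyranone by an α-prenylcinnamic N-methoxy-N-methylamide ⇒ C2=C3 Horner–Wadsworth–Emmons union of the MOM-protected aldehyde with an α-prenylated amide phosphonate.
5. Ring order: ring B is purchased, ring A closes in step 5, ring C closes in step 6 and is made unsaturated in step 7.

Key step: step 5

Assumption: the target has no stereocentre, so stereocentres that appear in passing (phosphonate α-carbon, carbinolamine carbon, C2/C3 of the flavanone) are racemic and are destroyed later; LDA and Mg(OMe)2 are used as commercial solutions.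

## Route

Step 1
Reactants: 1 4-hydroxy-2-methoxybenzaldehyde
Product: 2 2-methoxy-4-(methoxymethoxy)benzaldehyde
Conditions: MOMCl, K2CO3, acetone, 0 °C to rt
Reagents that add atoms: chloromethyl methyl ether (MOMCl), COCCl
Why: Williamson-type O-alkylation of the only acidic site: the 4-phenoxide, a vinylogous carboxylate of the aldehyde, is captured by the very reactive α-chloro ether, and the resulting acetal withstands all basic and oxidative steps up to step 8.

Step 2
Reactants: 3 diethyl (N-methoxy-N-methylcarbamoylmethyl)phosphonate; 4 prenyl bromide (1-bromo-3-methylbut-2-ene)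
Product: 6 diethyl [1-[methoxy(methyl)amino]-5-methyl-1-oxohex-4-en-2-yl]phosphonate (racemic), via sodium carbanion of the phosphonate 5 (not isolated)
Conditions: NaH (1.0 equiv), THF, 0 °C; then 4 (1.0 equiv), 0 °C to rt
Reagents that add atoms: none
Why: Alkylation of a stabilised phosphonate carbanion: NaH irreversibly removes a proton from the CH2 between P=O and the amide carbonyl, and the soft carbanion 5 displaces bromide at the primary carbon of 4 (SN2, no allylic transposition), one equivalent each of base and halide keeping double alkylation low, while the new stereocentre is racemic and is erased in step 3.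

Step 3
Reactants: 6 diethyl [1-[methoxy(methyl)amino]-5-methyl-1-oxohex-4-en-2-yl]phosphonate; 2 2-methoxy-4-(methoxymethoxy)benzaldehyde
Product: 8 (E)-N-methoxy-2-[2-methoxy-4-(methoxymethoxy)benzylidene]-N,5-dimethylhex-4-enamide, via sodium carbanion of the prenylated phosphonate 7 (not isolated)
Conditions: NaH, THF, 0 °C; then 2, rt to 60 °C
Reagents that add atoms: none
Why: Horner–Wadsworth–Emmons olefination: carbanion 7 adds reversibly to the aromatic aldehyde and the less crowded oxaphosphetane collapses faster, which should place the aryl group trans to the carboxamide (E), a minor Z isomer being removable by chromatography and the olefin geometry being lost anyway in steps 6 and 7.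

Step 4
Reactants: 8 (E)-N-methoxy-2-[2-methoxy-4-(methoxymethoxy)benzylidene]-N,5-dimethylhex-4-enamide; 9 4-hydroxy-6-methyl-2-pyranone
Product: 12 4-hydroxy-6-[(E)-3-[2-methoxy-4-(methoxymethoxy)benzylidene]-6-methyl-2-oxohept-5-enyl]pyran-2-one, via dilithio dianion of the pyranone 10 (not isolated), via tetrahedral dilithium adduct 11 (not isolated)
Conditions: 9 (2 equiv), LiN(iPr)2 (LDA, 4 equiv), THF–DMPU, −78 to −20 °C; then 8, −78 to 0 °C; cold 1 M HCl to pH 3
Reagents that add atoms: none
Why: C-acylation of a dienolate dianion by an N-methoxy-N-methylamide: after the 4-OH, LDA removes a proton from the vinylogous 6-methyl group, this last-formed and most nucleophilic carbon of 10 adds 1,2 to the amide carbonyl (the β-carbon is trisubstituted and deactivated by the dialkoxyaryl ring), and the chelated adduct 11 survives until the quench, so that neither a second addition nor protonation of 10 by the acidic product can interfere.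

Step 5
Reactants: 12 4-hydroxy-6-[(E)-3-[2-methoxy-4-(methoxymethoxy)benzylidene]-6-methyl-2-oxohept-5-enyl]pyran-2-one
Product: 15 (E)-2',4',6'-trihydroxy-2-methoxy-4-(methoxymethoxy)-α-prenylchalcone, via methyl triketo ester 13 (not isolated), via acylcyclohexanetrione tautomer 14 (not isolated)
Conditions: Mg(OMe)2 (8 equiv), MeOH, reflux, Ar; then 1 M HCl, 0 °C, to pH 3
Reagents that add atoms: none
Why: Magnesium-bound methoxide adds to the lactone carbonyl of 12, the acyl–O1 bond of the pyranone breaks, and the chain is set free as the magnesium enolate of methyl 3,5,7-triketo ester 13. The methylene flanked by the enone carbonyl (future C4) and the next ketone (future C5), which is the future C4a, then attacks the ester carbonyl (future C8a), methoxide leaves, and trione 14 tautomerises irreversibly to the phloroglucinol, so the C4a–C8a bond and ring A arise in one operation. The closest known reaction type is the biomimetic Claisen (Dieckmann-type) cyclisation of 6-(2-oxoalkyl)-4-hydroxy-2-pyranones and of 3,5,7-triketo esters to acylphloroglucinols under Mg(OMe)2 or methanolic hydroxide. Ring A closes 6-exo-trig at the ester carbonyl (enolendo with respect to the C5 enolate); no stereocentre is created and the E olefin is a spectator. The selectivity required is Claisen over aldol closure (ester α-carbon onto the C4 ketone, which would lead to a resorcylate), and the substrate secures it because the C4 carbonyl is conjugated to an electron-rich styrene, flanked by the fully substituted prenyl-bearing carbon and locked as a magnesium β-diketonate, which leaves the ester as the only free electrophile. Conjugate additions to the hindered, donor-substituted β-carbon are reversible whereas aromatisation is not, and in strong base the product stays open as its phenoxide, so a cold acidic quench should deliver 15, any 16 already formed being simply the product of step 6.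

Step 6
Reactants: 15 (E)-2',4',6'-trihydroxy-2-methoxy-4-(methoxymethoxy)-α-prenylchalcone
Product: 16 (±)-trans-(2R*,3S*)-5,7-dihydroxy-2-[2-methoxy-4-(methoxymethoxy)phenyl]-3-(3-methylbut-2-enyl)chroman-4-one
Conditions: NaOAc, EtOH, reflux
Reagents that add atoms: none
Why: Intramolecular oxa-Michael addition (6-endo-trig chalcone–flavanone isomerisation): under weak base either of the two equivalent ortho hydroxyls adds to the β-carbon, the equilibrium should lie on the flavanone side because the remaining ortho OH keeps its hydrogen bond to C4=O and the twisted α-substituted enone loses little conjugation, and reversible enolisation at C3 should settle the two transient stereocentres as the racemic trans (diequatorial) isomer.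

Step 7
Reactants: 16 (±)-trans-5,7-dihydroxy-2-[2-methoxy-4-(methoxymethoxy)phenyl]-3-(3-methylbut-2-enyl)chroman-4-one
Product: 17 5,7-dihydroxy-2-[2-methoxy-4-(methoxymethoxy)phenyl]-3-(3-methylbut-2-enyl)chromen-4-one
Conditions: DDQ (1.1 equiv), 1,4-dioxane, 80 °C
Reagents that add atoms: none
Why: Quinone dehydrogenation of a flavanone: hydride is taken from C2–H, which is benzylic to a 2,4-dialkoxyphenyl ring and α to O1 (the activation that makes dialkoxybenzyl ethers labile to DDQ), loss of the acidic C3 proton then gives the 4-pyranone and removes both stereocentres, and limiting the oxidant to about one equivalent spares the prenyl CH2.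

Step 8
Reactants: 17 5,7-dihydroxy-2-[2-methoxy-4-(methoxymethoxy)phenyl]-3-(3-methylbut-2-enyl)chromen-4-one
Product: 18 5,7-dihydroxy-2-(4-hydroxy-2-methoxyphenyl)-3-(3-methylbut-2-enyl)chromen-4-one (target)
Conditions: HCl (cat.), MeOH, 45 °C
Reagents that add atoms: none
Why: Acid-catalysed acetal exchange (MOM cleavage): protonation of the acetal releases the 4'-phenol and methanol takes up the methoxymethyl cation, under conditions mild enough that the trisubstituted prenyl olefin, which has no free ortho-phenol neighbour because 2' is a methyl ether, should be neither hydrated nor cyclised.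

## Compound list
1 | 4-hydroxy-2-methoxybenzaldehyde | COc1cc(O)ccc1C=O | starting material
2 | 2-methoxy-4-(methoxymethoxy)benzaldehyde | COCOc1ccc(C=O)c(OC)c1 | intermediate
3 | diethyl (N-methoxy-N-methylcarbamoylmethyl)phosphonate | CCOP(=O)(OCC)CC(=O)N(C)OC | starting material
4 | prenyl bromide (1-bromo-3-methylbut-2-ene) | CC(C)=CCBr | starting material
5 | sodium carbanion of phosphonate 3 (not isolated) | CCOP(=O)(OCC)[CH-]C(=O)N(C)OC.[Na+] | intermediate
6 | diethyl [1-[methoxy(methyl)amino]-5-methyl-1-oxohex-4-en-2-yl]phosphonate (racemic) | CCOP(=O)(OCC)C(CC=C(C)C)C(=O)N(C)OC | intermediate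
7 | sodium carbanion of phosphonate 6 (not isolated) | CCOP(=O)(OCC)[C-](CC=C(C)C)C(=O)N(C)OC.[Na+] | intermediate
8 | (E)-N-methoxy-2-[2-methoxy-4-(methoxymethoxy)benzylidene]-N,5-dimethylhex-4-enamide | COCOc1ccc(/C=C(\CC=C(C)C)C(=O)N(C)OC)c(OC)c1 | intermediate
9 | 4-hydroxy-6-methyl-2-pyranone | Cc1cc(O)cc(=O)o1 | starting material
10 | dilithio dianion of 9, deprotonated at 4-OH and 6-CH3 (not isolated) | [Li+].[Li+].[CH2-]c1cc([O-])cc(=O)o1 | intermediate
11 | tetrahedral dilithium adduct of 10 and 8, racemic at the carbinolamine carbon (not isolated) | COCOc1ccc(/C=C(\CC=C(C)C)C([O-])(Cc2cc([O-])cc(=O)o2)N(C)OC)c(OC)c1.[Li+].[Li+] | intermediate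
12 | 4-hydroxy-6-[(E)-3-[2-methoxy-4-(methoxymethoxy)benzylidene]-6-methyl-2-oxohept-5-enyl]pyran-2-one | COCOc1ccc(/C=C(\CC=C(C)C)C(=O)Cc2cc(O)cc(=O)o2)c(OC)c1 | intermediate
13 | methyl (E)-8-[2-methoxy-4-(methoxymethoxy)benzylidene]-11-methyl-3,5,7-trioxododec-10-enoate (not isolated) | COCOc1ccc(/C=C(\CC=C(C)C)C(=O)CC(=O)CC(=O)CC(=O)OC)c(OC)c1 | intermediate
14 | 2-[(E)-2-[2-methoxy-4-(methoxymethoxy)benzylidene]-5-methylhex-4-enoyl]cyclohexane-1,3,5-trione (not isolated) | COCOc1ccc(/C=C(\CC=C(C)C)C(=O)C2C(=O)CC(=O)CC2=O)c(OC)c1 | intermediate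
15 | (E)-2',4',6'-trihydroxy-2-methoxy-4-(methoxymethoxy)-α-prenylchalcone | COCOc1ccc(/C=C(\CC=C(C)C)C(=O)c2c(O)cc(O)cc2O)c(OC)c1 | intermediate
16 | (±)-trans-(2R*,3S*)-5,7-dihydroxy-2-[2-methoxy-4-(methoxymethoxy)phenyl]-3-(3-methylbut-2-enyl)chroman-4-one (racemate, 2R,3S enantiomer drawn) | COCOc1ccc([C@@H]2Oc3cc(O)cc(O)c3C(=O)[C@H]2CC=C(C)C)c(OC)c1 | intermediate
17 | 5,7-dihydroxy-2-[2-methoxy-4-(methoxymethoxy)phenyl]-3-(3-methylbut-2-enyl)chromen-4-one | COCOc1ccc(-c2oc3cc(O)cc(O)c3c(=O)c2CC=C(C)C)c(OC)c1 | intermediate
18 | 5,7-dihydroxy-2-(4-hydroxy-2-methoxyphenyl)-3-(3-methylbut-2-enyl)chromen-4-one (CNP0122041.0) | COc1cc(O)ccc1-c1oc2cc(O)cc(O)c2c(=O)c1CC=C(C)C | target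

## Step count and risks
Total step count: 8.
Longest linear sequence: 7 steps (1 → 2 → 8 → 12 → 15 → 16 → 17 → 18; the branch 3 → 6 → 8 has the same length).

Steps most likely to fail:

1. Step 5 (key step).
   - Risks: closure in the aldol mode instead of the Claisen mode; retro-Claisen fragmentation of the chain by methoxide; conjugate addition of a chain enolate to the enone; reluctance of the doubly deprotonated pyranone to open.
   - Fallback: it sets out from 8 and comes back at 18, and it brings ring A in ready-made instead of folding it. Phloroglucinol is treated with NaH and MOMCl in DMF to give 1,3,5-tris(methoxymethoxy)benzene F1. Directed ortho-lithiation (n-BuLi, THF, 0 °C) gives 2,4,6-tris(methoxymethoxy)phenyllithium F2, which is acylated by amide 8 (−78 °C to rt, NH4Cl quench) to give the tetra-MOM chalcone F3. Methanolic HCl removes all four acetals to give the tetrahydroxy chalcone F4. NaOAc in refluxing EtOH closes ring C to the 4'-hydroxyflavanone F5, and DDQ in dioxane dehydrogenates this directly to 18.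

2. Step 4.
   - Risks: slow addition of the delocalised, sparingly soluble dianion to a hindered amide; competing conjugate addition; base-induced loss of formaldehyde from the N–OMe group.
   - Fallback: it sets out from 8 and comes back at 12, and it replaces the acylation by an aldol addition followed by oxidation. iBu2AlH (THF, −78 °C) reduces 8 to the α-prenylcinnamaldehyde F6. Dianion 10, made as in step 4, adds 1,2 to this much more electrophilic carbonyl to give the racemic allylic alcohol F7. MnO2 in CH2Cl2 oxidises the allylic carbinol to 12.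

3. Step 7.
   - Risks: further hydride abstraction at the doubly allylic CH2 of the prenyl group; oxidative degradation of the free phloroglucinol ring; incomplete conversion.
   - Fallback: it sets out from 16 and comes back at 17, and it replaces hydride abstraction by a palladium enolate elimination. Soft enolisation and persilylation (TMSOTf, Et3N, CH2Cl2, −78 to 0 °C) gives the tris(trimethylsilyl) 2H-chromene enol ether F8. Saegusa–Ito oxidation with Pd(OAc)2 in MeCN gives the 5,7-bis(trimethylsilyl) flavone F9, and K2CO3 in MeOH strips the aryl silyl ethers to give 17. Any β-hydride loss toward the side chain should be corrected in the same basic treatment by prototropic shift to the more stable 4-pyranone.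

## Further compounds
F1 | step 5 | 1,3,5-tris(methoxymethoxy)benzene | COCOc1cc(OCOC)cc(OCOC)c1
F2 | step 5 | 2,4,6-tris(methoxymethoxy)phenyllithium | [Li]c1c(OCOC)cc(OCOC)cc1OCOC
F3 | step 5 | (E)-2-[2-methoxy-4-(methoxymethoxy)benzylidene]-5-methyl-1-[2,4,6-tris(methoxymethoxy)phenyl]hex-4-en-1-one | COCOc1ccc(/C=C(\CC=C(C)C)C(=O)c2c(OCOC)cc(OCOC)cc2OCOC)c(OC)c1
F4 | step 5 | (E)-2-(4-hydroxy-2-methoxybenzylidene)-5-methyl-1-(2,4,6-trihydroxyphenyl)hex-4-en-1-one | COc1cc(O)ccc1/C=C(\CC=C(C)C)C(=O)c1c(O)cc(O)cc1O
F5 | step 5 | (±)-trans-(2R*,3S*)-5,7-dihydroxy-2-(4-hydroxy-2-methoxyphenyl)-3-(3-methylbut-2-enyl)chroman-4-one | COc1cc(O)ccc1[C@@H]1Oc2cc(O)cc(O)c2C(=O)[C@H]1CC=C(C)C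
F6 | step 4 | (E)-2-[2-methoxy-4-(methoxymethoxy)benzylidene]-5-methylhex-4-enal | COCOc1ccc(/C=C(\CC=C(C)C)C=O)c(OC)c1
F7 | step 4 | 4-hydroxy-6-[(E)-2-hydroxy-3-[2-methoxy-4-(methoxymethoxy)benzylidene]-6-methylhept-5-enyl]pyran-2-one (racemic) | COCOc1ccc(/C=C(\CC=C(C)C)C(O)Cc2cc(O)cc(=O)o2)c(OC)c1
F8 | step 7 | 2-[2-methoxy-4-(methoxymethoxy)phenyl]-3-(3-methylbut-2-enyl)-4,5,7-tris(trimethylsilyloxy)-2H-chromene (racemic) | COCOc1ccc(C2Oc3cc(O[Si](C)(C)C)cc(O[Si](C)(C)C)c3C(O[Si](C)(C)C)=C2CC=C(C)C)c(OC)c1
F9 | step 7 | 2-[2-methoxy-4-(methoxymethoxy)phenyl]-3-(3-methylbut-2-enyl)-5,7-bis(trimethylsilyloxy)chromen-4-one | COCOc1ccc(-c2oc3cc(O[Si](C)(C)C)cc(O[Si](C)(C)C)c3c(=O)c2CC=C(C)C)c(OC)c1
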